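**Plan**

Ring numbering: C1 (C=O), C2 (C–OMe), C3 (=CH), C4 (CHOH), C5 (CH–farnesyl), C6 (CH–CH3). In the single six-membered ring, C4(OH)–C3=C2(OMe) is a vinylogous ester reduced at its carbonyl. C4 therefore traces back to an acyl carbon, and C3 to the nucleophilic CH2 end of a 2-methoxyallyl enol ether carried by C1.
Retrosynthetic cuts, in order: exchange of oxidation level between C1 and C4; C3–C4 (ring opening to an acid and an enol ether); C1–C2 (aldehyde plus 1-methoxyvinyllithium); C5–C6 (aldehyde enamine plus (E)-1-nitropropene); farnesyl CH2–CH2 (acetate enolate plus farnesyl bromide).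
Forward: the chain C4–C5–C6–C1–C2–C3 is built linearly, the only ring closes by acylation at C3–C4, then C4 is reduced and C1 oxidised.
Stereochemistry: C5 and C6 are set together by an (S)-diarylprolinol silyl ether catalyst (syn adduct, trans on the ring). C4 comes from a bulky hydride attacking the face opposite the C5 chain. Both E alkenes come with farnesyl bromide.

Key step: step 10

Remark: farnesyl means (2E,6E)-3,7,11-trimethyldodeca-2,6,10-trien-1-yl, the target ring numbering C1–C6 is used for all intermediates, and the carbinol carbon C1 made in step 7 is carried as a mixture of epimers (drawn without configuration) because step 14 oxidises it.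

**Step 1**
Reactants: 1 methyl acetate; 2 (2E,6E)-farnesyl bromide
Product: 4 methyl (4E,8E)-5,9,13-trimethyltetradeca-4,8,12-trienoate, via lithium enolate of methyl acetate 3 (not isolated)
Conditions: LiN(i-Pr)2 (2.2 equiv), 1 (2.4 equiv), THF, −78 °C; then 2 (1 equiv), DMPU, −78 to −40 °C
Reagents that add atoms: none
Why: Alkylation of a preformed lithium ester enolate by a primary allylic bromide (SN2) is routine, the excess of enolate kept cold holds back Claisen self-condensation, and the two E double bonds of 2 are not touched.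

**Step 2**
Reactants: 4 methyl (4E,8E)-5,9,13-trimethyltetradeca-4,8,12-trienoate
Product: 5 (4E,8E)-5,9,13-trimethyltetradeca-4,8,12-trienal
Conditions: i-Bu2AlH (1.1 equiv), toluene, −78 °C; MeOH quench, aq potassium sodium tartrate
Reagents that add atoms: none
Why: Partial reduction of an ester with i-Bu2AlH works because the tetrahedral aluminium alkoxide formed at −78 °C survives until the quench, so the aldehyde is released only after the hydride is destroyed.

**Step 3**
Reactants: 5 (4E,8E)-5,9,13-trimethyltetradeca-4,8,12-trienal; 6 (E)-1-nitropropene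
Product: 7 (2R,3R)-2-farnesyl-3-methyl-4-nitrobutanal
Conditions: (S)-2-[diphenyl(trimethylsilyloxy)methyl]pyrrolidine (10 mol %), 4-nitrophenol (10 mol %), 6 (1.5 equiv), toluene, 0 °C to rt
Reagents that add atoms: none
Why: Enamine-catalysed asymmetric Michael addition of an aldehyde to a nitroalkene: the E-enamine of 5 is shielded on one face by the CPh2(OSiMe3) group of the (S)-catalyst and meets the nitroalkene in a synclinal open transition state, which should set C5 (R) and C6 (R) in one event as the syn adduct that later reads as trans on the ring.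

**Step 4**
Reactants: 7 (2R,3R)-2-farnesyl-3-methyl-4-nitrobutanal
Product: 8 (2R,3R)-2-farnesyl-3-methyl-4-nitrobutanoic acid
Conditions: NaClO2, NaH2PO4, 2-methyl-2-butene (large excess), t-BuOH/H2O, 0 °C
Reagents that add atoms: sodium chlorite, [Na+].[O-]Cl=O
Why: Pinnick oxidation turns the configurationally fragile α-branched aldehyde into the acid at about pH 4 without epimerising C5, and the large excess of 2-methyl-2-butene intercepts HOCl before it can reach the three trisubstituted alkenes.

**Step 5**
Reactants: 8 (2R,3R)-2-farnesyl-3-methyl-4-nitrobutanoic acid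
Product: 9 methyl (2R,3R)-2-farnesyl-3-methyl-4-nitrobutanoate
Conditions: Me3SiCHN2, toluene/MeOH 4:1, 0 °C
Reagents that add atoms: (trimethylsilyl)diazomethane, C[Si](C)(C)C=[N+]=[N-]
Why: Esterification with Me3SiCHN2 needs no base, so the acidic CH2NO2 group is not alkylated, and the methyl ester is wanted as the leaving-group carrier for the base-induced lactonisation of step 7.

**Step 6**
Reactants: 9 methyl (2R,3R)-2-farnesyl-3-methyl-4-nitrobutanoate
Product: 11 methyl (2R,3R)-2-farnesyl-3-methyl-4-oxobutanoate, via sodium nitronate 10 (not isolated)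
Conditions: NaOMe (1.05 equiv), MeOH, 0 °C; then aq TiCl3 (4.5 equiv)/NH4OAc buffer (pH 5–6), THF, 0 °C to rt
Reagents that add atoms: water, O
Why: Reductive variant of the Nef reaction: only the nitro group (far more acidic than the ester α-CH) is deprotonated, trivalent titanium reduces the nitronate to the imine and the acetate buffer hydrolyses it to the aldehyde, so the strong mineral acid of the classical procedure, which would cyclise the polyene, is avoided.

**Step 7**
Reactants: 11 methyl (2R,3R)-2-farnesyl-3-methyl-4-oxobutanoate; 12 methyl vinyl ether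
Product: 15 (3R,4R)-3-farnesyl-5-(1-methoxyethenyl)-4-methyloxolan-2-one (C1 epimers), via 1-methoxyvinyllithium 13 (not isolated), via lithium alkoxide adduct 14 (not isolated)
Conditions: 12 (excess), t-BuLi (1.2 equiv), THF, −78 to 0 °C; then 11, −78 °C, warm to 0 °C; pH 7 phosphate buffer
Reagents that add atoms: none
Why: 1-Methoxyvinyllithium, the α-metalated vinyl ether used as an acetyl anion equivalent, adds to the aldehyde far faster than to the α-branched ester at −78 °C (1,2-addition), the C1 alkoxide then expels methoxide on warming to give the five-membered lactone without any acid, and the new C1 centre needs no control.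

**Step 8**
Reactants: 15 (3R,4R)-3-farnesyl-5-(1-methoxyethenyl)-4-methyloxolan-2-one
Product: 17 triethylsilyl (2R,3R)-2-farnesyl-5-methoxy-3-methyl-4-(triethylsilyloxy)hex-5-enoate, via potassium hydroxy carboxylate 16 (not isolated)
Conditions: KOH (1.1 equiv), THF/MeOH/H2O, rt; evaporate, toluene azeotrope; Et3SiCl (3 equiv), imidazole (5 equiv), DMF, 0 °C to rt
Reagents that add atoms: potassium hydroxide, [K+].[OH-]; chlorotriethylsilane, CC[Si](Cl)(CC)CC
Why: Saponification followed by exhaustive silylation of the dry hydroxy carboxylate is the standard way to hold a γ-hydroxy acid open, all operations are basic and so spare the enol ether, and hydroxide opens the lactone faster than it can enolise C5.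

**Step 9**
Reactants: 17 triethylsilyl (2R,3R)-2-farnesyl-5-methoxy-3-methyl-4-(triethylsilyloxy)hex-5-enoate
Product: 18 (2R,3R)-2-farnesyl-5-methoxy-3-methyl-4-(triethylsilyloxy)hex-5-enoic acid
Conditions: K2CO3, MeOH/THF/H2O, 0 °C; cold NaH2PO4 buffer (pH 6), Et2O extraction into a flask holding 2,6-lutidine; used at once
Reagents that add atoms: none
Why: Silyl esters undergo carbonate-mediated solvolysis far faster than secondary triethylsilyl ethers, so only the carboxyl group is freed, and the cold work-up at pH 6 into lutidine keeps the acid from protonating its own enol ether.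

**Step 10**
Reactants: 18 (2R,3R)-2-farnesyl-5-methoxy-3-methyl-4-(triethylsilyloxy)hex-5-enoic acid
Product: 20 (5R,6R)-6-farnesyl-3-methoxy-5-methyl-4-(triethylsilyloxy)cyclohex-2-en-1-one (target C4 ketone, C1 silyl ether), via acid chloride 19 (not isolated)
Conditions: 1-chloro-N,N,2-trimethylpropenylamine (1.05 equiv), 2,6-lutidine (3 equiv), CH2Cl2 (0.005 M), 0 °C, then 23 to 40 °C
Reagents that add atoms: none
Why: Proposed new method: the α-chloroenamine takes up the acid proton and hands over chloride, so acid chloride 19 arises without free HCl; the CH2 terminus C3 of the 1,1-disubstituted enol ether then attacks the acyl carbon C4, chloride departs, and 2,6-lutidine removes the doubly activated C3 proton of the C2 oxocarbenium ion to leave the C4(=O)–C3=C2(OMe) vinylogous ester. The closest known reaction type is the intermolecular C-acylation of alkyl vinyl ethers and 2-alkoxypropenes by acyl chlorides to β-alkoxy enones, established mainly for activated (perhalogenated or oxalyl) chlorides; new here is the ring-closing version with a plain α-branched alkanoyl chloride, in which the proximity of the two ends in a six-membered transition state is relied on to offset the lower electrophilicity. The only ring closes in the 6-(enolendo)-exo-trig mode, the C2=C3 bond ending inside the ring and the carbonyl oxygen outside it. No stereocentre is created: C5 and C6 are carried over, and C5, now α to a ketone, can at worst drift to the trans-diequatorial arrangement that is wanted. The selectivity needed is C-acylation at C3 ahead of enol ether protonation, chloride-induced demethylation of the oxocarbenium ion and attack by the farnesyl alkenes; HCl-free activation with base present from the start, high dilution, and the fact that the nearest trisubstituted alkene could only close a four-membered ring or an anti-Markovnikov five-membered ring should secure it. Should lutidine convert 19 into the ketene, the same C3 terminus adds to its central carbon and the zwitterion, unable to close a bicyclo[2.2.0]hexanone, collapses by proton transfer to the same product 20.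

**Step 11**
Reactants: 20 (5R,6R)-6-farnesyl-3-methoxy-5-methyl-4-(triethylsilyloxy)cyclohex-2-en-1-one
Product: 21 (1R,5R,6R)-6-farnesyl-3-methoxy-5-methyl-4-(triethylsilyloxy)cyclohex-2-en-1-ol (C4 hydroxyl cis to the C5 chain)
Conditions: LiBH(s-Bu)3 (2 equiv), THF, −78 to −40 °C; aq NaOH/H2O2, 0 °C
Reagents that add atoms: none
Why: 1,2-Reduction of a β-substituted cyclohexenone by a bulky trialkylborohydride: the methoxy group at C2 blocks conjugate delivery, and with farnesyl and methyl trans-diequatorial the reagent should take the equatorial trajectory on the face that carries C5–H, which places the C4 hydroxyl axial and cis to the chain (4R), while the basic work-up protects the acid-labile product.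

**Step 12**
Reactants: 21 (1R,5R,6R)-6-farnesyl-3-methoxy-5-methyl-4-(triethylsilyloxy)cyclohex-2-en-1-ol
Product: 22 the C4 tert-butyldimethylsilyl ether of 21 (C4 OSiMe2t-Bu, C1 OSiEt3)
Conditions: t-BuMe2SiOTf, 2,6-lutidine, CH2Cl2, −78 °C
Reagents that add atoms: tert-butyldimethylsilyl trifluoromethanesulfonate, CC(C)(C)[Si](C)(C)OS(=O)(=O)C(F)(F)F
Why: Silylation with a silyl triflate and a hindered pyridine base is fast even for an axial, flanked secondary alcohol and keeps the medium basic, which the acid-labile 3-methoxyallylic alcohol requires.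

**Step 13**
Reactants: 22 the bis-silyl ether (C4 OSiMe2t-Bu, C1 OSiEt3)
Product: 23 (4R,5R,6R)-4-(tert-butyldimethylsilyloxy)-5-farnesyl-2-methoxy-6-methylcyclohex-2-en-1-ol
Conditions: Bu4NF/AcOH 1:1 (1.2 equiv), THF, 0 °C
Reagents that add atoms: none
Why: Fluoride-induced desilylation discriminates by bulk at silicon, so the SiEt3 ether at C1 should go well before the SiMe2t-Bu ether at C4, and the acetate-buffered fluoride avoids the protic acid methods that would ionise the doubly allylic enol ether.

**Step 14**
Reactants: 23 (4R,5R,6R)-4-(tert-butyldimethylsilyloxy)-5-farnesyl-2-methoxy-6-methylcyclohex-2-en-1-ol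
Product: 24 (4R,5R,6R)-4-(tert-butyldimethylsilyloxy)-5-farnesyl-2-methoxy-6-methylcyclohex-2-en-1-one
Conditions: Dess–Martin periodinane, NaHCO3, CH2Cl2, 0 °C to rt
Reagents that add atoms: none
Why: Dess–Martin oxidation under bicarbonate buffer converts both C1 epimers into one ketone, turns the sensitive enol ether into a robust α-methoxy enone, and leaves C6 in its more stable equatorial (trans) arrangement.

**Step 15**
Reactants: 24 (4R,5R,6R)-4-(tert-butyldimethylsilyloxy)-5-farnesyl-2-methoxy-6-methylcyclohex-2-en-1-one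
Product: 25 (4R,5R,6R)-5-farnesyl-4-hydroxy-2-methoxy-6-methylcyclohex-2-en-1-one (CNP0534154.1)
Conditions: HF·pyridine, pyridine, THF, 0 °C to rt
Reagents that add atoms: none
Why: Fluoride cleavage of the remaining silyl ether with pyridine-buffered HF avoids the basic conditions under which a γ-hydroxy enone could isomerise or C6 could epimerise, and should give the target with C4, C5 and C6 all R.

**Compound list**

1 | methyl acetate | COC(C)=O | starting material
2 | (2E,6E)-farnesyl bromide | CC(C)=CCC/C(C)=C/CC/C(C)=C/CBr | starting material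
3 | lithium enolate of methyl acetate | COC(=C)[O-].[Li+] | intermediate
4 | methyl (4E,8E)-5,9,13-trimethyltetradeca-4,8,12-trienoate | COC(=O)CC/C=C(\C)CC/C=C(\C)CCC=C(C)C | intermediate
5 | (4E,8E)-5,9,13-trimethyltetradeca-4,8,12-trienal | O=CCC/C=C(\C)CC/C=C(\C)CCC=C(C)C | intermediate
6 | (E)-1-nitropropene | C/C=C/[N+](=O)[O-] | starting material
7 | (2R,3R)-2-farnesyl-3-methyl-4-nitrobutanal | O=C[C@H](C/C=C(\C)CC/C=C(\C)CCC=C(C)C)[C@@H](C)C[N+](=O)[O-] | intermediate
8 | (2R,3R)-2-farnesyl-3-methyl-4-nitrobutanoic acid | OC(=O)[C@H](C/C=C(\C)CC/C=C(\C)CCC=C(C)C)[C@@H](C)C[N+](=O)[O-] | intermediate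
9 | methyl (2R,3R)-2-farnesyl-3-methyl-4-nitrobutanoate | COC(=O)[C@H](C/C=C(\C)CC/C=C(\C)CCC=C(C)C)[C@@H](C)C[N+](=O)[O-] | intermediate
10 | sodium nitronate of 9 | COC(=O)[C@H](C/C=C(\C)CC/C=C(\C)CCC=C(C)C)[C@@H](C)C=[N+]([O-])[O-].[Na+] | intermediate
11 | methyl (2R,3R)-2-farnesyl-3-methyl-4-oxobutanoate | COC(=O)[C@H](C/C=C(\C)CC/C=C(\C)CCC=C(C)C)[C@@H](C)C=O | intermediate
12 | methyl vinyl ether | COC=C | starting material
13 | 1-methoxyvinyllithium | [Li]C(=C)OC | intermediate
14 | lithium alkoxide from addition of 13 to 11 | COC(=O)[C@H](C/C=C(\C)CC/C=C(\C)CCC=C(C)C)[C@@H](C)C([O-])C(OC)=C.[Li+] | intermediate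
15 | (3R,4R)-3-farnesyl-5-(1-methoxyethenyl)-4-methyloxolan-2-one | O=C1[C@H](C/C=C(\C)CC/C=C(\C)CCC=C(C)C)[C@@H](C)C(C(OC)=C)O1 | intermediate
16 | potassium (2R,3R)-2-farnesyl-4-hydroxy-5-methoxy-3-methylhex-5-enoate | [K+].[O-]C(=O)[C@H](C/C=C(\C)CC/C=C(\C)CCC=C(C)C)[C@@H](C)C(O)C(OC)=C | intermediate
17 | triethylsilyl (2R,3R)-2-farnesyl-5-methoxy-3-methyl-4-(triethylsilyloxy)hex-5-enoate | CC[Si](CC)(CC)OC(=O)[C@H](C/C=C(\C)CC/C=C(\C)CCC=C(C)C)[C@@H](C)C(O[Si](CC)(CC)CC)C(OC)=C | intermediate
18 | (2R,3R)-2-farnesyl-5-methoxy-3-methyl-4-(triethylsilyloxy)hex-5-enoic acid | OC(=O)[C@H](C/C=C(\C)CC/C=C(\C)CCC=C(C)C)[C@@H](C)C(O[Si](CC)(CC)CC)C(OC)=C | intermediate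
19 | (2R,3R)-2-farnesyl-5-methoxy-3-methyl-4-(triethylsilyloxy)hex-5-enoyl chloride | ClC(=O)[C@H](C/C=C(\C)CC/C=C(\C)CCC=C(C)C)[C@@H](C)C(O[Si](CC)(CC)CC)C(OC)=C | intermediate
20 | (5R,6R)-6-farnesyl-3-methoxy-5-methyl-4-(triethylsilyloxy)cyclohex-2-en-1-one | COC1=CC(=O)[C@H](C/C=C(\C)CC/C=C(\C)CCC=C(C)C)[C@@H](C)C1O[Si](CC)(CC)CC | intermediate
21 | (1R,5R,6R)-6-farnesyl-3-methoxy-5-methyl-4-(triethylsilyloxy)cyclohex-2-en-1-ol | COC1=C[C@H](O)[C@H](C/C=C(\C)CC/C=C(\C)CCC=C(C)C)[C@@H](C)C1O[Si](CC)(CC)CC | intermediate
22 | C4 tert-butyldimethylsilyl ether of 21 | COC1=C[C@H](O[Si](C)(C)C(C)(C)C)[C@H](C/C=C(\C)CC/C=C(\C)CCC=C(C)C)[C@@H](C)C1O[Si](CC)(CC)CC | intermediate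
23 | (4R,5R,6R)-4-(tert-butyldimethylsilyloxy)-5-farnesyl-2-methoxy-6-methylcyclohex-2-en-1-ol | COC1=C[C@H](O[Si](C)(C)C(C)(C)C)[C@H](C/C=C(\C)CC/C=C(\C)CCC=C(C)C)[C@@H](C)C1O | intermediate
24 | (4R,5R,6R)-4-(tert-butyldimethylsilyloxy)-5-farnesyl-2-methoxy-6-methylcyclohex-2-en-1-one | COC1=C[C@H](O[Si](C)(C)C(C)(C)C)[C@H](C/C=C(\C)CC/C=C(\C)CCC=C(C)C)[C@@H](C)C1=O | intermediate
25 | (4R,5R,6R)-5-farnesyl-4-hydroxy-2-methoxy-6-methylcyclohex-2-en-1-one | COC1=C[C@H](O)[C@H](C/C=C(\C)CC/C=C(\C)CCC=C(C)C)[C@@H](C)C1=O | target

**Step count**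

Total step count: 15. Longest linear sequence: 15 steps (from 1 and 2 to 25).

**Steps most likely to fail**

1. **Step 10 (ring closure).** The unactivated acyl chloride may acylate too slowly. Protonation and hydrolysis of the enol ether, chloride-induced O-demethylation of the oxocarbenium ion, or ketene dimerisation could then take over.
 The fallback uses known chemistry, a base-mediated intramolecular Claisen condensation in place of the electrophilic acylation. It sets out from acid 18, which Me3SiCHN2 converts into the methyl ester F1. Oxalic acid on wet silica gel in CH2Cl2 at 0 °C hydrolyses only the enol ether and gives the methyl ketone F2. KOt-Bu in THF at 0 °C closes the same C3–C4 bond by attack of the methyl ketone enolate on the ester and gives the cyclohexane-1,3-dione F3. O-methylation with Me3SiCHN2 gives two vinylogous esters. The C2-methoxy isomer is 20, where the fallback rejoins the route. It is separated from the C4-methoxy isomer F4, which aqueous LiOH returns to F3.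

2. **Step 11 (C4 reduction).** Facial selectivity may be poor, because in the half-chair only the axial hydrogen at C6 hinders the axial trajectory and the two C1 epimers may behave differently. Reduction of the deactivated vinylogous ester carbonyl may also be sluggish.
 The fallback replaces direct stereocontrol by late inversion and sets out from enone 20. i-Bu2AlH in toluene at −78 °C, a small hydride that prefers axial attack, gives the trans alcohol F5. The operations of steps 12 to 15 then give in turn the silyl ether F6, the C1 alcohol F7, the ketone F8 and the 4-epi hydroxy enone F9. At that stage the enol ether is deactivated by the C1 carbonyl. A Mitsunobu reaction (4-nitrobenzoic acid, PPh3, diisopropyl azodicarboxylate, THF, 0 °C) can therefore invert C4 and give the 4-nitrobenzoate F10. K2CO3 in MeOH at 0 °C releases 25, where the fallback ends.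

3. **Step 6 (Nef reaction).** The nitronate may be reduced incompletely or too far, C6 may epimerise next to the new aldehyde, and the polyene may be damaged if the buffer is overrun.
 The fallback is a two-stage, redox-neutral route through an isolable oxime and sets out from nitro ester 9. Benzyl bromide, KOH and catalytic tetrabutylammonium iodide in THF O-benzylate the nitronate, and the nitronic ester fragments under the basic conditions to the aldoxime F11. Transoximation with aqueous glyoxylic acid in THF at room temperature then frees aldehyde 11, where the route is rejoined.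

**Further compounds**

F1 | step 10 | methyl (2R,3R)-2-farnesyl-5-methoxy-3-methyl-4-(triethylsilyloxy)hex-5-enoate | COC(=O)[C@H](C/C=C(\C)CC/C=C(\C)CCC=C(C)C)[C@@H](C)C(O[Si](CC)(CC)CC)C(OC)=C
F2 | step 10 | methyl (2R,3R)-2-farnesyl-3-methyl-5-oxo-4-(triethylsilyloxy)hexanoate | COC(=O)[C@H](C/C=C(\C)CC/C=C(\C)CCC=C(C)C)[C@@H](C)C(O[Si](CC)(CC)CC)C(C)=O
F3 | step 10 | (5R,6R)-6-farnesyl-5-methyl-4-(triethylsilyloxy)cyclohexane-1,3-dione | O=C1CC(=O)[C@H](C/C=C(\C)CC/C=C(\C)CCC=C(C)C)[C@@H](C)C1O[Si](CC)(CC)CC
F4 | step 10 | (4R,5R)-4-farnesyl-3-methoxy-5-methyl-6-(triethylsilyloxy)cyclohex-2-en-1-one | O=C1C=C(OC)[C@H](C/C=C(\C)CC/C=C(\C)CCC=C(C)C)[C@@H](C)C1O[Si](CC)(CC)CC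
F5 | step 11 | (1S,5R,6R)-6-farnesyl-3-methoxy-5-methyl-4-(triethylsilyloxy)cyclohex-2-en-1-ol | COC1=C[C@@H](O)[C@H](C/C=C(\C)CC/C=C(\C)CCC=C(C)C)[C@@H](C)C1O[Si](CC)(CC)CC
F6 | step 11 | C4 tert-butyldimethylsilyl ether of F5 | COC1=C[C@@H](O[Si](C)(C)C(C)(C)C)[C@H](C/C=C(\C)CC/C=C(\C)CCC=C(C)C)[C@@H](C)C1O[Si](CC)(CC)CC
F7 | step 11 | (4S,5R,6R)-4-(tert-butyldimethylsilyloxy)-5-farnesyl-2-methoxy-6-methylcyclohex-2-en-1-ol | COC1=C[C@@H](O[Si](C)(C)C(C)(C)C)[C@H](C/C=C(\C)CC/C=C(\C)CCC=C(C)C)[C@@H](C)C1O
F8 | step 11 | (4S,5R,6R)-4-(tert-butyldimethylsilyloxy)-5-farnesyl-2-methoxy-6-methylcyclohex-2-en-1-one | COC1=C[C@@H](O[Si](C)(C)C(C)(C)C)[C@H](C/C=C(\C)CC/C=C(\C)CCC=C(C)C)[C@@H](C)C1=O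
F9 | step 11 | (4S,5R,6R)-5-farnesyl-4-hydroxy-2-methoxy-6-methylcyclohex-2-en-1-one | COC1=C[C@@H](O)[C@H](C/C=C(\C)CC/C=C(\C)CCC=C(C)C)[C@@H](C)C1=O
F10 | step 11 | (1R,5R,6R)-6-farnesyl-3-methoxy-5-methyl-4-oxocyclohex-2-en-1-yl 4-nitrobenzoate | COC1=C[C@H](OC(=O)c2ccc(cc2)[N+](=O)[O-])[C@H](C/C=C(\C)CC/C=C(\C)CCC=C(C)C)[C@@H](C)C1=O
F11 | step 6 | methyl (2R,3R)-2-farnesyl-4-(hydroxyimino)-3-methylbutanoate | COC(=O)[C@H](C/C=C(\C)CC/C=C(\C)CCC=C(C)C)[C@@H](C)C=NO
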